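**Assumption:** the target SMILES contains no stereocentres (the C10=C11 alkene sits in a ring and the pyran CMe2 carbon is symmetric). The target is therefore achiral, no enantiocontrol is needed, and nothing in the route can scramble stereochemistry.

## Retrosynthetic overview
1. The gem-dimethyl-2H-pyran is formed last. A 6π-oxa-electrocyclization of the dienone from dibenzo[b,f]oxepin-10(11H)-one C11-H2 and prenal gives it, and the two phenols are released by Pd-catalysed deallylation.
2. The seven-membered oxepine ring is formed before that, by intramolecular SNAr of the ring-A phenoxide onto an o-fluoroaryl ketone in a deoxybenzoin.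
3. The deoxybenzoin comes from a ring-B aryllithium plus a ring-A Weinreb amide.
4. The prenyl group is put on the resorcinol-type ring A early, at the position ortho to one OH and para to the other.
5. Ring B carries a para-O-allyl group from the start; the ring-A 4-OH is allylated once the oxepine is closed.

## Route

**Step 1**
Reactants: 1 (2,4-dihydroxyphenylacetic acid); 2 (N,O-dimethylhydroxylamine hydrochloride)
Product: 3 (2-(2,4-dihydroxyphenyl)-N-methoxy-N-methylacetamide)
Conditions: EDCI·HCl, HOBt, i-Pr2NEt, DMF, rt, 16 h
Reagents that add atoms: none beyond the listed reactant 2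
Why: Carbodiimide amide coupling. If the acid closes onto the ortho-OH to give the coumaranone, that aryl ester is opened by the amine to the same Weinreb amide. No stereocentre is involved.

**Step 2**
Reactants: 3; 4 (prenyl bromide)
Product: 5 (2-[2,4-dihydroxy-5-(3-methylbut-2-en-1-yl)phenyl]-N-methoxy-N-methylacetamide)
Conditions: 4 (1.1 equiv), NaOH (2.2 equiv), H2O, 0 °C to rt, 3 h; then aqueous NH4Cl
Reagents that add atoms: none beyond the listed reactant 4
Why: Phenoxide C-alkylation in water (an SN2 reaction) goes at C5. That carbon is ortho to the 4-O⁻ and para to the 2-O⁻, so it is the most nucleophilic and least hindered ring carbon. The between-oxygens C3 is disfavoured.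

**Step 3**
Reactants: 6 (4-bromo-3-fluorophenol); 7 (allyl bromide)
Product: 8 (4-(allyloxy)-1-bromo-2-fluorobenzene)
Conditions: 7 (1.2 equiv), K2CO3, acetone, reflux, 6 h
Reagents that add atoms: none beyond the listed reactant 7
Why: Williamson O-allylation. This gives a protecting group that survives strong base and is removed under neutral Pd(0) conditions at the end.

**Step 4**
Reactants: 5; 8
Product: 9 (1-[4-(allyloxy)-2-fluorophenyl]-2-[2,4-dihydroxy-5-(3-methylbut-2-en-1-yl)phenyl]ethan-1-one)
Conditions: (i) 5, NaH (2.1 equiv), THF, 0 °C; (ii) ArLi from 8 (3 equiv) and n-BuLi (3 equiv), THF, −78 °C; add the phenoxide solution, warm to 0 °C; NH4Cl quench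
Reagents that add atoms: none beyond the listed reactant 8
Why: Weinreb ketone synthesis. The chelated tetrahedral intermediate stops at the ketone, and the electron-rich phenoxide ring disfavours enolization. Br/Li exchange at −78 °C avoids benzyne formation from the o-fluoroaryllithium.

**Step 5**
Reactants: 9
Product: 10 (7-(allyloxy)-3-hydroxy-2-(3-methylbut-2-en-1-yl)dibenzo[b,f]oxepin-10(11H)-one)
Conditions: Cs2CO3 (2.5 equiv), DMF (0.02 M), 110 °C, 12 h
Reagents that add atoms: none
Why: Intramolecular SNAr (7-membered ring closure). The ring-A 2-phenoxide is the only phenoxide that can reach the fluorine ortho to the ketone, so the 4-OH stays free and the diaryl ether forms regiospecifically. Loss of HF is the only change.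

**Step 6**
Reactants: 10; 7 (allyl bromide)
Product: 11 (3,7-bis(allyloxy)-2-(3-methylbut-2-en-1-yl)dibenzo[b,f]oxepin-10(11H)-one)
Conditions: 7 (1.1 equiv), K2CO3, acetone, reflux, 4 h
Reagents that add atoms: none beyond the listed reactant 7
Why: Williamson O-allylation of the only free phenol. This masks it so it cannot form a chromene with prenal in the next step. Mild K2CO3 does not alkylate the ketone CH2.

**Step 7**
Reactants: 11; 12 (prenal, 3-methylbut-2-enal)
Product: 13 (3,7-bis(allyloxy)-2-prenyl-pyrano-fused dibenzoxepine, the bis-allyl ether of the target)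
Conditions: 12 (4 equiv), ethylenediammonium diacetate (0.2 equiv), toluene, 4 Å MS, 110 °C (sealed tube), 12 h
Reagents that add atoms: none beyond the listed reactant 12
Why: Knoevenagel-type aldol condensation at the acidic C11-H2 (benzylic and α to the ketone) gives the aryl dienone O=C10–C11=CH–CH=CMe2. Amine catalysis equilibrates it to the Z isomer, which undergoes thermal 6π-oxa-electrocyclization to the 2,2-dimethyl-2H-pyran with C10(–O)=C11. No stereocentre is formed.

**Step 8**
Reactants: 13
Product: 14 (target)
Conditions: Pd(PPh3)4 (10 mol%), K2CO3 (3 equiv), MeOH, rt, 4 h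
Reagents that add atoms: none
Why: Pd(0)-catalysed aryl allyl ether cleavage under basic, non-acidic conditions, with methoxide as the allyl scavenger. It leaves the acid-sensitive pyran enol ether and the prenyl alkene intact.

## Compound list
1 | 2,4-dihydroxyphenylacetic acid | OC(=O)Cc1ccc(O)cc1O | starting material
2 | N,O-dimethylhydroxylamine hydrochloride | CONC.Cl | starting material
3 | 2-(2,4-dihydroxyphenyl)-N-methoxy-N-methylacetamide | CON(C)C(=O)Cc1ccc(O)cc1O | intermediate
4 | prenyl bromide | CC(C)=CCBr | starting material
5 | 2-[2,4-dihydroxy-5-(3-methylbut-2-en-1-yl)phenyl]-N-methoxy-N-methylacetamide | CON(C)C(=O)Cc1cc(CC=C(C)C)c(O)cc1O | intermediate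
6 | 4-bromo-3-fluorophenol | Oc1ccc(Br)c(F)c1 | starting material
7 | allyl bromide | C=CCBr | starting material
8 | 4-(allyloxy)-1-bromo-2-fluorobenzene | C=CCOc1ccc(Br)c(F)c1 | intermediate
9 | 1-[4-(allyloxy)-2-fluorophenyl]-2-[2,4-dihydroxy-5-prenylphenyl]ethan-1-one | C=CCOc1ccc(C(=O)Cc2cc(CC=C(C)C)c(O)cc2O)c(F)c1 | intermediate
10 | 7-(allyloxy)-3-hydroxy-2-prenyldibenzo[b,f]oxepin-10(11H)-one | O=C1Cc2cc(CC=C(C)C)c(O)cc2Oc2cc(OCC=C)ccc21 | intermediate
11 | 3,7-bis(allyloxy)-2-prenyldibenzo[b,f]oxepin-10(11H)-one | O=C1Cc2cc(CC=C(C)C)c(OCC=C)cc2Oc2cc(OCC=C)ccc21 | intermediate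
12 | prenal (3-methylbut-2-enal) | CC(C)=CC=O | starting material
13 | bis-allyl ether of the target | CC(C)=CCc1cc2c(cc1OCC=C)Oc1cc(OCC=C)ccc1C1=C2C=CC(C)(C)O1 | intermediate
14 | target (achiral, no stereocentres) | CC(C)=CCc1cc2c(cc1O)Oc1cc(O)ccc1C1=C2C=CC(C)(C)O1 | target

Total steps: 8 (step 3 is a parallel branch). Longest linear sequence: 7 (steps 1, 2, 4, 5, 6, 7, 8).

## Three steps most likely to fail
1. **Step 2, C-prenylation.** Yield and selectivity can be poor because of O- versus C-alkylation, C3 versus C5 attack and di-prenylation. Fallback: brominate the Weinreb amide 3 with NBS at C5 (the same ortho/para site), then cross-couple with prenyl-9-BBN (Pd, Suzuki). Alternatively, O-allylate, Claisen-rearrange, then cross-metathesize with 2-methyl-2-butene.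
2. **Step 5, seven-membered SNAr.** The para-O-allyl group deactivates the ring, and the ketone may enolize under the carbonate. Fallback: form the diaryl ether first by intermolecular SNAr between a methyl 2-hydroxy-4-allyloxy-phenylacetate and methyl 2-fluoro-4-allyloxybenzoate. Then close the ring by Dieckmann condensation (KOt-Bu) and decarboxylate to give the same oxepinone.
3. **Step 7, condensation and electrocyclization.** The open dienone may be favoured over the pyran, or prenal may self-condense. Fallback: stepwise route. Form the LDA enolate of 11 (−78 °C) and add prenal to give the aldol. Dehydrate with MsCl/Et3N then DBU to the dienone. Heat in toluene to drive the oxa-6π closure.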